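**Strategy**

The C8–CH2 bond of the target is traced back to an O5–CH2 bond. The precursor is (2S)-5,7-bis(prenyloxy)flavanone, made from bought 5,7-dihydroxychromone by two O-prenylations and a rhodium-catalysed asymmetric phenyl addition that sets C2. The last step exploits the peri arrangement of the ring C carbonyl oxygen at C4 and the ether oxygen at C5 of ring A. Eu(fod)3 chelates this pair only, so the O5 prenyl group alone leaves oxygen, passes through C6 and, by a second [3,3] shift, ends on C8, the position para to C5. The same operation frees the 5-OH and leaves the O7 ether untouched.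

Key step: step 4

Remark on the chemistry (assumption): the (S)-atropisomer of MeO-F12-BIPHEP, that is (6,6'-dimethoxybiphenyl-2,2'-diyl)bis[bis(3,4,5-trifluorophenyl)phosphane], is assumed to deliver the 2S product, by analogy with the usual facial sense of rhodium/biaryl-bisphosphine additions to cyclic enones. The absolute configuration of 7 should be confirmed by CD and chiral HPLC on the first run, and the (R)-ligand should be used instead if the sense proves opposite.

**Route**

Step 1
Reactants: 1 5,7-dihydroxychromone; 2 prenyl bromide (1-bromo-3-methylbut-2-ene)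
Product: 3 5-hydroxy-7-(prenyloxy)chromone
Conditions: 2 (1.05 equiv), K2CO3 (1.2 equiv), acetone, 25–40 °C
Reagents that add atoms: prenyl bromide (2), CC(C)=CCBr
Why: Williamson etherification (SN2 at the primary allylic bromide), in which the 7-OH is the acidic, vinylogous-acid phenol while the 5-OH is held in a hydrogen bond to the C4 carbonyl, so one equivalent of weak base and bromide at low temperature should alkylate O7 alone, and the chromone, which has no stereocenter, is not endangered by this mild base.

Step 2
Reactants: 3 5-hydroxy-7-(prenyloxy)chromone; 4 prenol (3-methylbut-2-en-1-ol)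
Product: 5 5,7-bis(prenyloxy)chromone
Conditions: 4 (1.5 equiv), PPh3 (1.5 equiv), DIAD (1.5 equiv), THF, 0 °C to rt
Reagents that add atoms: prenol (4), CC(C)=CCO
Why: Mitsunobu etherification, in which the hydrogen-bonded 5-OH is still acidic enough to protonate the PPh3–DIAD betaine and its phenoxide displaces the prenyl oxyphosphonium ion at the primary carbon in a neutral medium, which avoids the C-alkylation and allylic transposition that a hard base could cause.

Step 3
Reactants: 5 5,7-bis(prenyloxy)chromone; 6 phenylboronic acid
Product: 7 (2S)-5,7-bis(prenyloxy)flavanone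
Conditions: 6 (3 equiv), pre-formed [Rh(OH)((S)-MeO-F12-BIPHEP)]2 (1.5 mol %), toluene, H2O (2 equiv), 40 °C, no base, stopped at full conversion of 5
Reagents that add atoms: phenylboronic acid (6), OB(O)c1ccccc1
Why: Rhodium-catalysed asymmetric 1,4-addition of an arylboronic acid (Hayashi–Miyaura type), in which transmetalation gives a phenyl complex of monovalent rhodium whose electron-poor biaryl bisphosphine lets the chromone C2=C3 bond insert through one face only, setting C2 as S, and water protonates the rhodium enolate without any base, while the trisubstituted prenyl alkenes and the aryl allyl ethers are inert to this catalyst.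

Step 4
Reactants: 7 (2S)-5,7-bis(prenyloxy)flavanone
Product: 10 CNP0292726.1 = (2S)-5-hydroxy-7-(prenyloxy)-8-prenylflavanone, via C6 ortho-dienone 8 (not isolated), via C8 para-dienone 9 (not isolated)
Conditions: Eu(fod)3 (10 mol %; fod = 6,6,7,7,8,8,8-heptafluoro-2,2-dimethyloctane-3,5-dionate), dry acid-free CHCl3, 60 °C, Ar; chromatography to remove any 6-(1,1-dimethylallyl) isomer
Reagents that add atoms: none
Why: Trivalent europium forms a six-membered chelate between the C4 carbonyl oxygen and O5 and so weakens only the O5–CH2 bond; a charge-accelerated aromatic Claisen [3,3] shift places a 1,1-dimethylallyl group on C6 (dienone 8), a Cope [3,3] shift across C6–C7=C8 carries it to C8 with a second allylic inversion that restores the linear prenyl group (dienone 9), and tautomerisation gives the phenol. The closest known reaction type is the Eu(fod)3-catalysed para-Claisen–Cope rearrangement of 5-O-prenylflavanones that carry an acyl or acetal group on O7; the new feature here is only that the O7 substituent is a second prenyl ether acting as spectator. No ring is closed and no stereocenter is made; C2 is not involved, and the neutral, base-free medium offers no route to the ring-opened chalcone through which flavanones racemise. Selection between the two ethers should follow from the lack of any carbonyl partner for chelation at O7 and from the fact that an unactivated aryl prenyl ether rearranges only far above 60 °C. Selection of C8 over C6 as the terminus should follow because C4a is substituted, C8 is the only para position of C5, and the Cope shift of the non-aromatic dienone 8 should outrun its enolisation in a non-basic medium at moderate temperature. The product is a sink, since its 5-OH is hydrogen-bonded to the C4 carbonyl and the C8 prenyl group has no free ortho hydroxyl to cyclise onto; the enantiomeric purity of 10 should be compared with that of 7 by chiral HPLC.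

**Compound list**

1 | 5,7-dihydroxychromone (5,7-dihydroxy-4H-chromen-4-one) | O=c1ccoc2cc(O)cc(O)c12 | starting material
2 | prenyl bromide (1-bromo-3-methylbut-2-ene) | CC(C)=CCBr | starting material
3 | 5-hydroxy-7-(3-methylbut-2-enyloxy)chromone | CC(C)=CCOc1cc(O)c2c(c1)occc2=O | intermediate
4 | prenol (3-methylbut-2-en-1-ol) | CC(C)=CCO | starting material
5 | 5,7-bis(3-methylbut-2-enyloxy)chromone | CC(C)=CCOc1cc(OCC=C(C)C)c2c(c1)occc2=O | intermediate
6 | phenylboronic acid | OB(O)c1ccccc1 | starting material
7 | (2S)-5,7-bis(3-methylbut-2-enyloxy)-2-phenylchroman-4-one | CC(C)=CCOc1cc(OCC=C(C)C)c2c(c1)O[C@H](c1ccccc1)CC2=O | intermediate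
8 | (2S)-6-(2-methylbut-3-en-2-yl)-7-(3-methylbut-2-enyloxy)-2-phenyl-2,3-dihydro-4H-chromene-4,5(6H)-dione (C6 ortho-dienone, C6 configuration not controlled) | CC(C)=CCOC1=CC2=C(C(=O)C[C@@H](c3ccccc3)O2)C(=O)C1C(C)(C)C=C | intermediate
9 | (2S)-8-(3-methylbut-2-enyl)-7-(3-methylbut-2-enyloxy)-2-phenyl-2,3-dihydro-4H-chromene-4,5(8H)-dione (C8 para-dienone, C8 configuration not controlled) | CC(C)=CCOC1=CC(=O)C2=C(O[C@H](c3ccccc3)CC2=O)C1CC=C(C)C | intermediate
10 | CNP0292726.1, (2S)-5-hydroxy-8-(3-methylbut-2-enyl)-7-(3-methylbut-2-enyloxy)-2-phenylchroman-4-one | CC(C)=CCOc1cc(O)c2c(c1CC=C(C)C)O[C@H](c1ccccc1)CC2=O | target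

**Count**

Total steps: 4. Longest linear sequence: 4 steps (1 to 3 to 5 to 7 to 10).

**Steps most likely to fail**

Step 4. The relay may lose site control because the second prenyl ether is drawn in, through ionisation or migration of the O7 group or crossover of allyl fragments between the two oxygens. The fallback sets out from 1 and comes back at 10. It runs the rearrangement on the substrate class for which it is established, with an acyl group on O7, and attaches the O7 prenyl ether last under neutral conditions. Compound 1 is acetylated at the non-chelated 7-OH only (Ac2O 1.05 equiv, pyridine, 0 °C) to 7-acetoxy-5-hydroxychromone F1. Mitsunobu etherification with 4 (PPh3, DIAD, THF) gives 7-acetoxy-5-(prenyloxy)chromone F2. Addition of 6 with [Rh(OH)((S)-MeO-F12-BIPHEP)]2 under the conditions of step 3 gives (2S)-7-acetoxy-5-(prenyloxy)flavanone F3. Eu(fod)3 (10 mol %, CHCl3, 60 °C) then moves the only allyl ether present, through the acetoxy C6 ortho-dienone F4 and the acetoxy C8 para-dienone F5 (neither isolated), to give (2S)-7-acetoxy-5-hydroxy-8-prenylflavanone F6. The aryl acetate is hydrolysed with NH4OAc in aqueous methanol at room temperature to (2S)-5,7-dihydroxy-8-prenylflavanone F7. A Mitsunobu reaction with 4 (1.05 equiv each of PPh3 and DIAD, THF, 0 °C) etherifies the more acidic, non-chelated 7-OH and gives 10.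

Step 3. Facial discrimination at C2 may be poor because the peri 5-prenyloxy group crowds the catalyst pocket, or configuration may be partly lost during a slow run. The fallback sets out from 5 and comes back at 7. The phenyl group is added without any demand on enantiocontrol, using [Rh(OH)(rac-MeO-F12-BIPHEP)]2 under the conditions of step 3, to give racemic 5,7-bis(prenyloxy)flavanone F8. Kinetic resolution by Noyori-type asymmetric transfer hydrogenation follows (RuCl(p-cymene)(TsDPEN), TsDPEN = N-tosyl-1,2-diphenylethane-1,2-diamine, HCO2H/Et3N, EtOAc, rt, taken slightly beyond half conversion). The catalyst antipode is chosen in a pilot run as the one that reduces the 2R ketone faster. The reduction should convert the unwanted enantiomer into (2R,4R)-5,7-bis(prenyloxy)flavan-4-ol F9, which is removed by chromatography, and leave the 2S ketone 7. The isolated prenyl alkenes should not be reduced by this hydride-transfer catalyst.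

Step 2. Activation of the hydrogen-bonded 5-OH may be too slow, so that the betaine is consumed by side reactions of prenol before the phenol is etherified. The fallback sets out from 3 and comes back at 5, and makes no new compound (F0). The dehydrative coupling is replaced by alkylation of the pre-formed phenoxide with 2 (Cs2CO3, DMF, rt). This is acceptable at this stage because the chromone, unlike a flavanone, has no stereocenter and no retro-oxa-Michael pathway, and a soft counter-ion in a dipolar solvent should favour O- over C-alkylation.

**Further compounds**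

F1 | step 4 | 7-acetoxy-5-hydroxychromone | CC(=O)Oc1cc(O)c2c(c1)occc2=O
F2 | step 4 | 7-acetoxy-5-(3-methylbut-2-enyloxy)chromone | CC(=O)Oc1cc(OCC=C(C)C)c2c(c1)occc2=O
F3 | step 4 | (2S)-7-acetoxy-5-(3-methylbut-2-enyloxy)-2-phenylchroman-4-one | CC(=O)Oc1cc(OCC=C(C)C)c2c(c1)O[C@H](c1ccccc1)CC2=O
F4 | step 4 | (2S)-7-acetoxy-6-(2-methylbut-3-en-2-yl)-2-phenyl-2,3-dihydro-4H-chromene-4,5(6H)-dione (acetoxy C6 ortho-dienone) | CC(=O)OC1=CC2=C(C(=O)C[C@@H](c3ccccc3)O2)C(=O)C1C(C)(C)C=C
F5 | step 4 | (2S)-7-acetoxy-8-(3-methylbut-2-enyl)-2-phenyl-2,3-dihydro-4H-chromene-4,5(8H)-dione (acetoxy C8 para-dienone) | CC(=O)OC1=CC(=O)C2=C(O[C@H](c3ccccc3)CC2=O)C1CC=C(C)C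
F6 | step 4 | (2S)-7-acetoxy-5-hydroxy-8-(3-methylbut-2-enyl)-2-phenylchroman-4-one | CC(=O)Oc1cc(O)c2c(c1CC=C(C)C)O[C@H](c1ccccc1)CC2=O
F7 | step 4 | (2S)-5,7-dihydroxy-8-(3-methylbut-2-enyl)-2-phenylchroman-4-one | Oc1cc(O)c2c(c1CC=C(C)C)O[C@H](c1ccccc1)CC2=O
F8 | step 3 | racemic 5,7-bis(3-methylbut-2-enyloxy)-2-phenylchroman-4-one | CC(C)=CCOc1cc(OCC=C(C)C)c2c(c1)OC(c1ccccc1)CC2=O
F9 | step 3 | (2R,4R)-5,7-bis(3-methylbut-2-enyloxy)-2-phenylchroman-4-ol | CC(C)=CCOc1cc(OCC=C(C)C)c2c(c1)O[C@@H](c1ccccc1)C[C@H]2O
F0 | step 2 | none | none
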